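**Retrosynthetic overview**
1. The γ-lactone (C6–O) and the C6–C7 bond are cut last: iodolactonisation and ring-closing metathesis close ring B on a bicycle whose C8/C9 substituents are already trans.
2. The bicyclo[3.2.2]nonenedione (ring C plus the C15–C17 bridge) comes from a Diels–Alder reaction between an (E)-enal carrying ring A and a 3-hydroxytropone that is dearomatised in the same flask by enol hydroxylation.
3. The hydroxytropone comes from 2,3-dimethylfuran by a dearomative (4+3) cycloaddition with a chloro-oxyallyl cation, followed by bridge opening and loss of HCl.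
4. Ring A comes from 2-methylresorcinol: dearomative hydrogenation/methylation to the symmetric dione, then enoate formation, CBS reduction, and vinyl conjugate addition with aldol trapping to build the C10 quaternary centre.
5. Ring order: A (from the arene), seven-membered ring (from the furan), ring C and bridge (Diels–Alder), ring B (metathesis), lactone.

Assumption: stereochemistry is taken exactly as written in the SMILES. Carbons are numbered C1–C10 for rings A/B (C3 OAc, C4 CMe2, C6 lactone oxygen, C8 CH3, C10 bears the lactone carbonyl) and C11–C17 for the bridged part (C11 CH bridgehead, C12=C13, C14 CO2Me bridgehead, C15 and C17 ketones, C16 carbinol).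

**Route**

Step 1
Reactants: 1 2-methylresorcinol
Product: 3 2,2-dimethylcyclohexane-1,3-dione, via sodium 2-methylcyclohexane-1,3-dionate 2 (not isolated)
Conditions: H2 (70 bar), Raney Ni, NaOH (1 equiv), H2O, 50 °C; then MeI, 1,4-dioxane/H2O, 80 °C
Reagents that add atoms: iodomethane [CH3]I
Why: Hydrogenation of the resorcinolate monoanion stops at the vinylogous carboxylate (dearomative partial reduction of a resorcinol), which is then C-methylated in water (alkylation of a cyclic 1,3-diketone enolate) to the achiral dione; no stereocentre is formed.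

Step 2
Reactants: 3 2,2-dimethylcyclohexane-1,3-dione
Product: 4 tert-butyl 3,3-dimethyl-2,4-dioxocyclohexane-1-carboxylate
Conditions: LiN(SiMe3)2 (2.2 equiv), THF, −78 °C; Boc2O, −78 → 0 °C; aq. HCl
Reagents that add atoms: di-tert-butyl dicarbonate CC(C)(C)OC(=O)OC(=O)OC(C)(C)C
Why: The lithium enolate of the only enolisable position is C-acylated by Boc2O (Claisen-type acylation) and the second equivalent of base stores the acidic β-keto ester as its enolate; C10 stays enolisable, so no stereocentre is defined.

Step 3
Reactants: 4 tert-butyl 3,3-dimethyl-2,4-dioxocyclohexane-1-carboxylate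
Product: 5 tert-butyl 3,3-dimethyl-4-oxo-2-(trifluoromethylsulfonyloxy)cyclohex-1-ene-1-carboxylate
Conditions: Tf2O, i-Pr2NEt, CH2Cl2, −78 → 0 °C
Reagents that add atoms: trifluoromethanesulfonic anhydride O=S(=O)(OS(=O)(=O)C(F)(F)F)C(F)(F)F
Why: O-sulfonylation of the β-keto ester enol (enol triflate formation) fixes the future C5=C10 double bond.

Step 4
Reactants: 5 tert-butyl 3,3-dimethyl-4-oxo-2-(trifluoromethylsulfonyloxy)cyclohex-1-ene-1-carboxylate
Product: 6 tert-butyl 3,3-dimethyl-4-oxocyclohex-1-ene-1-carboxylate
Conditions: Pd(OAc)2 (5 mol %), PPh3, HCO2H, Et3N, DMF, 60 °C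
Reagents that add atoms: none
Why: Palladium-catalysed formate reduction of the vinyl triflate (Cacchi-type hydrogenolysis) replaces OTf by H without touching the ketone or the ester, leaving C5 as the free β-position of the enoate.

Step 5
Reactants: 6 tert-butyl 3,3-dimethyl-4-oxocyclohex-1-ene-1-carboxylate
Product: 8 tert-butyl (4S)-4-acetoxy-3,3-dimethylcyclohex-1-ene-1-carboxylate, via tert-butyl (4S)-4-hydroxy-3,3-dimethylcyclohex-1-ene-1-carboxylate 7 (not isolated)
Conditions: (R)-2-methyl-CBS-oxazaborolidine (10 mol %), BH3·SMe2, THF, −20 °C; MeOH; then Ac2O, pyridine, DMAP, 23 °C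
Reagents that add atoms: acetic anhydride CC(=O)OC(C)=O
Why: Corey–Bakshi–Shibata reduction distinguishes the quaternary CMe2 side from the CH2 side of the ketone and sets C3 as (S) by reagent control, and acetylation in the same flask installs the C3 acetate of the target.

Step 6
Reactants: 8 tert-butyl (4S)-4-acetoxy-3,3-dimethylcyclohex-1-ene-1-carboxylate; 9 (E)-3-ethoxy-2-methylprop-2-enal
Product: 12 ring A enal, via silyl ketene acetal 10 (not isolated), via aldol adduct 11 (not isolated)
Conditions: CH2=CHMgBr, CuBr·SMe2 (10 mol %), Me3SiCl, DMPU, THF, −78 °C; then 9, Sc(OTf)3 (10 mol %), CH2Cl2, −78 → −20 °C; then 1 M HCl, THF, 23 °C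
Reagents that add atoms: vinylmagnesium bromide C=C[Mg]Br; water O
Why: Copper-catalysed, Me3SiCl-accelerated conjugate addition (Kuwajima–Nakamura conditions) delivers vinyl to C5 by axial attack anti to the pseudoequatorial C3 acetate (the trans-3,5 rule of cyclohexenone-type acceptors), the ketene acetal then adds to 9 in a Mukaiyama aldol reaction anti to the new vinyl group so that C10 becomes quaternary with the ester cis to the vinyl, and acid-induced allylic transposition of the β-ethoxy allylic alcohol releases the (E)-enal.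

Step 7
Reactants: 13 2,2-dimethyl-1,3-dioxane-4,6-dione (Meldrum's acid); 14 2,2-dichloropropanoyl chloride
Product: 16 methyl 4,4-dichloro-3-oxopentanoate, via acyl Meldrum's acid 15 (not isolated)
Conditions: pyridine, CH2Cl2, 0 → 23 °C; then MeOH, 65 °C
Reagents that add atoms: methanol CO
Why: C-acylation of Meldrum's acid followed by methanolysis with loss of acetone and CO2 is the standard Oikawa–Yonemitsu β-keto ester synthesis; no stereocentre.

Step 8
Reactants: 16 methyl 4,4-dichloro-3-oxopentanoate; 17 2,3-dimethylfuran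
Product: 20 methyl 5-hydroxy-2,3,6-trimethyl-7-oxocyclohepta-1,3,5-triene-1-carboxylate, via chloro oxabicycle 18 (not isolated), via chlorohydrin dienone 19 (not isolated)
Conditions: Et3N, CF3CH2OH, 0 → 23 °C (17 in excess); then DBU, MeCN, 50 °C
Reagents that add atoms: none
Why: Proposed new method: amine-induced enolisation of 16 toward C2 and loss of one chloride gives a chloro(methoxycarbonyl)oxyallyl cation whose cationic carbon is attacked by the free α-position of the furan and whose enolate carbon closes onto the methyl-bearing α-carbon (Föhlisch-type dearomative (4+3) cycloaddition), after which DBU opens the oxygen bridge by β-elimination from the β-keto ester and the chlorohydrin loses HCl (epoxide formation and isomerisation) to aromatise to the hydroxytropone; the closest known reaction type is the Föhlisch cycloaddition followed by base-mediated conversion of 8-oxabicyclo[3.2.1]oct-6-en-3-ones into tropones.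

Step 9
Reactants: 20 methyl 5-hydroxy-2,3,6-trimethyl-7-oxocyclohepta-1,3,5-triene-1-carboxylate; 12 ring A enal
Product: 22 aldehyde cycloadduct, via hydroxy dienedione 21 (not isolated)
Conditions: dimethyldioxirane, acetone, −20 °C (20 used in 2.5-fold excess over 12); evaporate; then 12, CH2Cl2, 12 kbar, 25 °C
Reagents that add atoms: dimethyldioxirane CC1(C)OO1
Why: Proposed new method: dimethyldioxirane epoxidises the enol double bond of the hydroxytropone and so breaks its aromaticity to give the ortho-quinol-like α-hydroxy dienedione 21, whose cisoid diene adds the (E)-enal under pressure in a Diels–Alder reaction with the formyl-bearing carbon bonding to the ester-bearing terminus (ortho rule and least hindered pairing C9–C11), on the diene face syn to the hydroxyl (O–H···O=C hydrogen bond, as in ortho-quinol cycloadditions) and with the formyl group exo, so that the alkene geometry fixes C8 and C9 trans and C11, C14 and C16 follow from the bicyclic framework, while attack anti to the axial tert-butyl ester of the A(1,3)-minimised enal conformer selects the matching enantiomer of racemic 21 (kinetic resolution, hence its excess) and ties the new stereocentres to C10; the closest known reaction type is hydroxylative phenol dearomatisation followed by ortho-quinol Diels–Alder reaction.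

Step 10
Reactants: 22 aldehyde cycloadduct
Product: 23 divinyl cycloadduct
Conditions: Zn, CH2Br2, TiCl4, THF/CH2Cl2, 0 → 23 °C
Reagents that add atoms: dibromomethane BrCBr
Why: Takai–Lombardo methylenation is non-basic and converts the neopentyl aldehyde chemoselectively in the presence of the hindered ketones, the esters and the base-sensitive α-hydroxy β-diketone; no stereocentre is touched.

Step 11
Reactants: 23 divinyl cycloadduct
Product: 24 ring B cyclohexene tert-butyl ester
Conditions: second-generation Hoveyda–Grubbs catalyst (10 mol %), toluene (2 mM), 80 °C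
Reagents that add atoms: none
Why: Ring-closing olefin metathesis between the two monosubstituted vinyl groups (the tetrasubstituted C12=C13 alkene is inert) closes ring B with loss of ethylene, and because C8 and C9 are already trans only the trans-fused ring can form.

Step 12
Reactants: 24 ring B cyclohexene tert-butyl ester
Product: 26 iodolactone, via carboxylic acid 25 (not isolated)
Conditions: CF3CO2H, CH2Cl2, 0 °C; evaporate; then N-iodosuccinimide, MeCN, 0 °C, dark
Reagents that add atoms: N-iodosuccinimide O=C1CCC(=O)N1I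
Why: Acidolysis removes only the tert-butyl ester, and the free C10 acid then undergoes kinetically controlled iodolactonisation (anti addition through the iodonium ion with diaxial opening), which can deliver oxygen only to C6 from the face of the carboxyl group and so sets C6 and forms the γ-lactone while the C14 methyl ester stays inert.

Step 13
Reactants: 26 iodolactone
Product: 27 penicimeroterpenoid A
Conditions: Bu3SnH, AIBN (cat.), toluene, 80 °C
Reagents that add atoms: none
Why: Tin hydride radical dehalogenation replaces the iodine at C7 by hydrogen (C7 becomes CH2 and is not a stereocentre) without affecting any other stereocentre and gives the target.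

**Compound list**

1 | 2-methylresorcinol (2-methylbenzene-1,3-diol) | Cc1c(O)cccc1O | starting material
2 | sodium 2-methylcyclohexane-1,3-dionate | CC1=C([O-])CCCC1=O.[Na+] | intermediate
3 | 2,2-dimethylcyclohexane-1,3-dione | CC1(C)C(=O)CCCC1=O | intermediate
4 | tert-butyl 3,3-dimethyl-2,4-dioxocyclohexane-1-carboxylate (racemic, enolised) | CC(C)(C)OC(=O)C1CCC(=O)C(C)(C)C1=O | intermediate
5 | tert-butyl 3,3-dimethyl-4-oxo-2-(trifluoromethylsulfonyloxy)cyclohex-1-ene-1-carboxylate | CC(C)(C)OC(=O)C1=C(OS(=O)(=O)C(F)(F)F)C(C)(C)C(=O)CC1 | intermediate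
6 | tert-butyl 3,3-dimethyl-4-oxocyclohex-1-ene-1-carboxylate | CC(C)(C)OC(=O)C1=CC(C)(C)C(=O)CC1 | intermediate
7 | tert-butyl (4S)-4-hydroxy-3,3-dimethylcyclohex-1-ene-1-carboxylate | CC(C)(C)OC(=O)C1=CC(C)(C)[C@@H](O)CC1 | intermediate
8 | tert-butyl (4S)-4-acetoxy-3,3-dimethylcyclohex-1-ene-1-carboxylate | CC(C)(C)OC(=O)C1=CC(C)(C)[C@@H](OC(C)=O)CC1 | intermediate
9 | (E)-3-ethoxy-2-methylprop-2-enal | CCO/C=C(C)/C=O | starting material
10 | silyl ketene acetal: tert-butyl trimethylsilyl ketene acetal of the 4-acetoxy-3,3-dimethyl-2-vinylcyclohexane ester (vinyl trans to acetoxy) | CC(C)(C)OC(O[Si](C)(C)C)=C1CC[C@H](OC(C)=O)C(C)(C)[C@H]1C=C | intermediate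
11 | aldol adduct: tert-butyl 4-acetoxy-1-[(E)-3-ethoxy-1-hydroxy-2-methylallyl]-3,3-dimethyl-2-vinylcyclohexane-1-carboxylate (ester cis to vinyl, carbinol epimers) | CCO/C=C(C)/C(O)[C@]1(C(=O)OC(C)(C)C)CC[C@H](OC(C)=O)C(C)(C)[C@H]1C=C | intermediate
12 | ring A enal: tert-butyl (4S)-4-acetoxy-3,3-dimethyl-1-[(E)-2-methyl-3-oxoprop-1-enyl]-2-vinylcyclohexane-1-carboxylate (ester cis to vinyl, acetoxy trans to vinyl) | O=C/C(C)=C/[C@]1(C(=O)OC(C)(C)C)CC[C@H](OC(C)=O)C(C)(C)[C@H]1C=C | intermediate
13 | 2,2-dimethyl-1,3-dioxane-4,6-dione (Meldrum's acid) | CC1(C)OC(=O)CC(=O)O1 | starting material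
14 | 2,2-dichloropropanoyl chloride | CC(Cl)(Cl)C(=O)Cl | starting material
15 | 5-(2,2-dichloropropanoyl)-2,2-dimethyl-1,3-dioxane-4,6-dione | CC1(C)OC(=O)C(C(=O)C(C)(Cl)Cl)C(=O)O1 | intermediate
16 | methyl 4,4-dichloro-3-oxopentanoate | COC(=O)CC(=O)C(C)(Cl)Cl | intermediate
17 | 2,3-dimethylfuran | Cc1occc1C | starting material
18 | methyl 4-chloro-1,4,7-trimethyl-3-oxo-8-oxabicyclo[3.2.1]oct-6-ene-2-carboxylate (racemic) | COC(=O)C1C(=O)C(C)(Cl)C2C=C(C)C1(C)O2 | intermediate
19 | methyl 6-chloro-5-hydroxy-2,3,6-trimethyl-7-oxocyclohepta-1,3-diene-1-carboxylate (racemic) | COC(=O)C1=C(C)C(C)=CC(O)C(C)(Cl)C1=O | intermediate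
20 | methyl 5-hydroxy-2,3,6-trimethyl-7-oxocyclohepta-1,3,5-triene-1-carboxylate (a 3-hydroxytropone) | COC(=O)C1=C(C)C(C)=CC(O)=C(C)C1=O | intermediate
21 | methyl 6-hydroxy-2,3,6-trimethyl-5,7-dioxocyclohepta-1,3-diene-1-carboxylate (racemic) | COC(=O)C1=C(C)C(C)=CC(=O)C(C)(O)C1=O | intermediate
22 | aldehyde cycloadduct: bicyclo[3.2.2]non-6-ene-2,4-dione with C14 CO2Me, C16 OH/CH3, C12=C13 dimethyl, C8 carrying CH3 and CHO, C9 carrying H and the ring A unit (C10 CO2t-Bu, C5 vinyl, C3 OAc) | COC(=O)[C@@]12C(=O)[C@](C)(O)C(=O)[C@@H](C(C)=C1C)[C@@H]([C@]3(C(=O)OC(C)(C)C)CC[C@H](OC(C)=O)C(C)(C)[C@H]3C=C)[C@]2(C)C=O | intermediate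
23 | divinyl cycloadduct: as 22 with CH=CH2 in place of CHO at C8 | COC(=O)[C@@]12C(=O)[C@](C)(O)C(=O)[C@@H](C(C)=C1C)[C@@H]([C@]3(C(=O)OC(C)(C)C)CC[C@H](OC(C)=O)C(C)(C)[C@H]3C=C)[C@]2(C)C=C | intermediate
24 | ring B cyclohexene tert-butyl ester: tetracycle with C6=C7 and C10 CO2t-Bu | COC(=O)[C@@]12C(=O)[C@](C)(O)C(=O)[C@@H](C(C)=C1C)[C@H]1[C@]3(C(=O)OC(C)(C)C)CC[C@H](OC(C)=O)C(C)(C)[C@H]3C=C[C@@]12C | intermediate
25 | carboxylic acid: as 24 with C10 CO2H | COC(=O)[C@@]12C(=O)[C@](C)(O)C(=O)[C@@H](C(C)=C1C)[C@H]1[C@]3(C(=O)O)CC[C@H](OC(C)=O)C(C)(C)[C@H]3C=C[C@@]12C | intermediate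
26 | iodolactone: 7-iodo derivative of the target (iodine trans to the lactone oxygen) | COC(=O)[C@@]12C(=O)[C@](C)(O)C(=O)[C@@H](C(C)=C1C)[C@H]1[C@]34CC[C@H](OC(C)=O)C(C)(C)[C@H]3[C@H]([C@H](I)[C@@]12C)OC4=O | intermediate
27 | penicimeroterpenoid A | COC(=O)[C@@]12C(=O)[C@](C)(O)C(=O)[C@@H](C(C)=C1C)[C@H]1[C@]34CC[C@H](OC(C)=O)C(C)(C)[C@H]3[C@H](C[C@@]12C)OC4=O | target

**Step count and risks**

Total step count: 13. Longest linear sequence: 11 steps (1 to 27 through steps 1–6 and 9–13).

Most likely to fail, first: step 9. The diene and the enal are both electron-poor and hindered, and the enal face selection rests on a conformational argument that could favour the wrong diastereomer. The fallback sets out from 12 and comes back at 22. Reduce 12 with NaBH4/CeCl3·7H2O to the allylic alcohol F1, condense F1 and freshly made 21 with PhB(OH)2 (toluene, molecular sieves) to the mixed phenylboronate F2, and heat so that a tethered, inverse-demand intramolecular Diels–Alder reaction gives the cyclic boronate cycloadduct F3. The tether holds C7 on the side of the diketone bridge and the diene face on the side of the oxygen. Transesterification with 2,2-dimethylpropane-1,3-diol releases the cycloadduct diol F4, whose primary alcohol is oxidised with Dess–Martin periodinane to 22.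

Second: step 11. Both vinyl groups sit next to quaternary carbons and the ring formed is a strained trans-fused one. The fallback sets out from 22 and comes back at 24. Olefinate 22 with the salt-free ylide from (hex-5-enyl)triphenylphosphonium bromide at −78 °C to the relay triene F5. Its unhindered terminal olefin loads the ruthenium, cyclopentene is expelled, and the carbene is placed directly on C7 for closure onto the C5 vinyl group (relay ring-closing metathesis), giving 24. This addresses slow initiation at the hindered vinyl groups but not the ring strain itself.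

Third: step 6. Conjugate addition next to a quaternary carbon and an aldol reaction that forms a quaternary centre may be slow or poorly selective. The fallback sets out from 8 and comes back at 12. Run the same copper-catalysed vinyl addition, but trap the ketene acetal with HC(OMe)3/Me3SiOTf to give the dimethyl acetal F6, hydrolyse it (aqueous oxalic acid) to the quaternary aldehyde F7, and carry out a Wittig reaction of F7 with 2-(triphenylphosphoranylidene)propanal (toluene, 90 °C) to reach 12.

Further compounds
F1 | step 9 | allylic alcohol from 12 (CH2OH in place of CHO) | OC/C(C)=C/[C@]1(C(=O)OC(C)(C)C)CC[C@H](OC(C)=O)C(C)(C)[C@H]1C=C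
F2 | step 9 | mixed phenylboronate of 21 and F1 | COC(=O)C1=C(C)C(C)=CC(=O)C(C)(OB(c2ccccc2)OC/C(C)=C/[C@]2(C(=O)OC(C)(C)C)CC[C@H](OC(C)=O)C(C)(C)[C@H]2C=C)C1=O
F3 | step 9 | cyclic phenylboronate cycloadduct (boron bridging the C16 oxygen and the C7 oxygen) | COC(=O)[C@@]12C(=O)[C@](C)(OB(c3ccccc3)OC4)C(=O)[C@@H](C(C)=C1C)[C@@H]([C@]3(C(=O)OC(C)(C)C)CC[C@H](OC(C)=O)C(C)(C)[C@H]3C=C)[C@@]24C
F4 | step 9 | cycloadduct diol (CH2OH at C8 in place of CHO of 22) | COC(=O)[C@@]12C(=O)[C@](C)(O)C(=O)[C@@H](C(C)=C1C)[C@@H]([C@]3(C(=O)OC(C)(C)C)CC[C@H](OC(C)=O)C(C)(C)[C@H]3C=C)[C@]2(C)CO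
F5 | step 11 | relay triene (hepta-1,6-dienyl group at C8 in place of CHO of 22) | COC(=O)[C@@]12C(=O)[C@](C)(O)C(=O)[C@@H](C(C)=C1C)[C@@H]([C@]3(C(=O)OC(C)(C)C)CC[C@H](OC(C)=O)C(C)(C)[C@H]3C=C)[C@]2(C)C=CCCCC=C
F6 | step 6 | ring A dimethyl acetal (CH(OMe)2 at C10) | COC(OC)[C@]1(C(=O)OC(C)(C)C)CC[C@H](OC(C)=O)C(C)(C)[C@H]1C=C
F7 | step 6 | ring A quaternary aldehyde (CHO at C10) | O=C[C@]1(C(=O)OC(C)(C)C)CC[C@H](OC(C)=O)C(C)(C)[C@H]1C=C
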